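**Conventions and assumptions.** Locants follow flavonoid usage for the chromanone half (O1, C2, C3, C4, C4a–C8a; ring A is its benzo ring, ring B the aryl group on C2, ring C the pyranone). The flavan half carries double primes (ring D is its benzo ring, ring E its dihydropyran, ring G the aryl group on C2''). Ring F is the furan O7''–C2–C3–C8''–C7''. The descriptors read from the SMILES are 2R, 3R, 2''S. Compounds 4, 10 and 13 are taken as purchasable.

## Analysis of the target

Target 22 contains seven rings: a fused pentacycle A–C–F–D–E and two 4-hydroxyphenyl groups (ring B on C2, ring G on C2''). Rings C and F share the C2–C3 bond. C2 is a ketal carbon bonded to O1, O7'' and ring B; C3 is a tertiary carbinol bonded to the C4 ketone and to C8'' of ring D. There are three stereocentres: C2 (R) and C3 (R), which are locked cis by the six/five ring fusion and so amount to one stereochemical decision, and C2'' (S), which is four bonds from C3 and cannot relay its configuration. Sensitive groups are the five phenols (oxidation), the mixed diaryl ketal (acid), the tertiary α-ketol (base, acyl shifts) and the p-hydroxybenzylic ether C2''–O1'' (acid, hydrogenolysis). The difficulty lies in two adjacent fully substituted carbons at ketal and carbinol oxidation level between three electron-rich arenes, in setting their absolute configuration independently of C2'', and in differentiating six phenolic oxygens, two of which (O1, O7'') end up as ring atoms. The feature used is that C3 lies between C4 (bonded to C4a of ring A) and C2 (bonded to O7'' of ring D) and is itself bonded to C8''. Removing the C3 hydroxyl and the C2–O1 bond therefore leaves a 3-aroyl-2-arylbenzofuran that already holds every other bond of the core, and that benzofuran can be assembled in one operation from an alkyne, an aryl iodide and carbon monoxide.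

## Retrosynthetic reasoning

**22 ⇒ 21.** The five phenols are unmasked last from the pentabenzyl ether 21. Free phenols would not survive the oxidation that creates C2 and C3, and benzyl ethers come off under neutral conditions that leave the ketal and the α-ketol alone.

**21 ⇒ 19 (through 20).** The C3–O bond and the C2–O1 bond are cut. This turns both new stereocentres into the planar C2=C3 bond of benzofuran 19, whose ring A phenol sits next to C2. In the forward direction an oxygen atom must be delivered to one face of C2=C3 to give epoxide 20. The phenol then opens 20 at C2, and the ring fusion allows only the cis ketal, so a single face selection fixes both centres.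

**19 ⇒ 18 ⇒ 12 + 16 + 17.** After masking O1 as a methoxymethyl ether (18), three bonds are cut at once: C4–C4a, C3–C4 and C2–O7''. This is the most convergent cut available: it separates ring A (iodide 16), the carbonyl carbon (carbon monoxide, 17) and the flavan-alkyne 12, and it leaves no hindered aryl–aryl bond to be made. The forward reaction has to carbonylate 16 on zerovalent palladium and use the resulting acyl complex to trigger attack of the 7''-oxygen of 12 on its own alkyne.

**12 ⇒ 11 ⇒ 9 + 10, and 9 ⇒ 8.** The C8''–alkyne bond is cut (cross-coupling of iodide 9 with alkyne 10); the alkyne carbon bonded to ring D is the future C3 and the one bonded to ring B the future C2. O7'' stays masked in 11 so that the coupling cannot close the furan prematurely. The iodine is introduced on the fully protected flavan 8, where the position between O1'' and O7'' is the least hindered activated site.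

**8 ⇒ 7 ⇒ 6 ⇒ 5 ⇒ 3 + 4.** Ring E is opened at C2''–O1'', giving carbinol 7; the forward closure inverts the carbinol, so 7 must be R. Carbinol 7 comes from ketone 6 by asymmetric reduction, which is where C2'' is set. Ketone 6 comes from enone 5 by saturation, and 5 from aldehyde 3 and ketone 4 by aldol condensation (cut at C3''–C4'').

**3 ⇒ 2 ⇒ 1.** The three oxygens of 1 are told apart by their relation to the formyl group: the para oxygen (future O7'') is masked first, then one of the two ortho oxygens (future O5''), leaving the chelated one as the future O1''.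

**16 ⇒ 15 ⇒ 14 ⇒ 13.** The C–I bond is cut back to aryllithium 15, made by metalation of 14 next to its methoxymethyl ether. The same ether that directs the metalation is the removable mask of O1.

## Alternatives that were turned down

**Alternative 1: hydroxyflavanone from an α-aryl chalcone.**
- Disconnection: C2–O1 and the C3–O bond of ring C, back to the α-(flavan-8''-yl)-2'-hydroxychalcone A1, in which C3–C8'' already exists.
- Forward key step: catalytic asymmetric nucleophilic epoxidation of A1, then 6-endo opening of the epoxide at benzylic C2 by the 2'-phenoxide to give the 3-hydroxy-3-arylflavanone A2.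
- For: asymmetric peroxide epoxidation of chalcones is among the best-developed catalytic oxidations, so control at C3 has a stronger pedigree than the oxidation of step 14.
- Against: A1 is a trisubstituted enone whose α-aryl group has two ortho oxygens, so it is twisted and shielded, and peroxide addition would be slow. The 6'-benzyloxy group of ring A favours the competing 5-exo closure to aurone-type products. A2 still has hydrogen on C2, so the ketal level and the C2–O7'' bond would need a further dehydrogenative etherification at a position no more activated than C2''–H.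
- Comparison: the chosen route brings C2 in as an alkyne carbon, already at the right oxidation level, and needs one oxidation event instead of two.

**Alternative 2: flavone epoxide opened by the ring D phenol.**
- Disconnection: C3–O and C2–O7'' (ring F), back to the 3-(7''-hydroxyflavan-8''-yl)flavone A3 with ring C intact.
- Forward key step: enantioselective epoxidation of C2=C3 of A3 and 5-exo attack of the 7''-phenol at C2, giving the pentabenzyl ether A4 (identical with 21).
- For: the oxidation mirrors step 14 but acts on a pyranone double bond, which gives up less aromatic stabilisation than a furan. On that step this alternative is at least as good, and it reaches 21 directly.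
- Against: A3 requires the C3–C8'' bond between a flavone carbon flanked by C4=O and ring B and an arene carbon flanked by two oxygens. That is a tetra-ortho-substituted biaryl-type coupling, and it also creates an axis of hindered rotation. The 7''-oxygen must be differentiated anyway.
- Comparison: the chosen route makes the same C3–C8'' connection as an arene–alkyne bond, where the linear sp carbon removes the steric problem, and attaches ring A through carbon monoxide.

**Alternative 3: isoflavone by oxidative 1,2-aryl shift.**
- Disconnection: C3–C8'' (formed by migration) and O1–C2, back to the 2'-hydroxychalcone A5 that carries ring D as its β-aryl group.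
- Forward key step: Tl(NO3)3 or PhI(OAc)2 in methanol moves ring D from the β- to the α-carbon; acid then closes ring C to the isoflavone A6.
- For: A5 comes from a simple aldol condensation, no hindered cross-coupling is needed, and an electron-rich aryl group migrates readily.
- Against: A6 has hydrogen on C2. Ring B, the C2–O7'' bond and the C3 oxygen are all missing, so C2 would have to be arylated to reach a compound of type A3 before the endgame of alternative 2 could start. The oxidants also attack electron-rich arenes and benzylic ethers such as ring D and C2''–H, and no stereocentre is addressed.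
- Comparison: this is the longest route; the chosen strategy installs ring B together with the alkyne.

Key step: step 12

## Route

Step 1
Reactants: 1 2,4,6-trihydroxybenzaldehyde
Product: 2 2,6-dihydroxy-4-(methoxymethoxy)benzaldehyde
Conditions: MOMCl (1.0 equiv), i-Pr2NEt (1.1 equiv), THF, 0 °C
Reagents that add atoms: chloromethyl methyl ether (MOMCl), COCCl
Why: O-alkylation; the 4-hydroxyl is the only one not hydrogen-bonded to the formyl group and is the most acidic, so one equivalent of MOMCl should alkylate it preferentially, and any bis-ether is removed by chromatography.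

Step 2
Reactants: 2 2,6-dihydroxy-4-(methoxymethoxy)benzaldehyde
Product: 3 2-(benzyloxy)-6-hydroxy-4-(methoxymethoxy)benzaldehyde
Conditions: BnBr (1.05 equiv), K2CO3 (1.1 equiv), DMF, rt
Reagents that add atoms: benzyl bromide, BrCc1ccccc1
Why: Williamson etherification; the two hydroxyls are equivalent, and after the first benzylation the remaining one is held in a strong hydrogen bond to the aldehyde, which should stop the reaction at the monobenzyl ether.

Step 3
Reactants: 3 2-(benzyloxy)-6-hydroxy-4-(methoxymethoxy)benzaldehyde; 4 4'-benzyloxyacetophenone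
Product: 5 (E)-3-[2-(benzyloxy)-6-hydroxy-4-(methoxymethoxy)phenyl]-1-[4-(benzyloxy)phenyl]prop-2-en-1-one
Conditions: KOH (50% aq), EtOH, rt to 40 °C; then AcOH to pH 6
Reagents that add atoms: none
Why: Claisen–Schmidt condensation; the enolate of 4 adds to the aldehyde (present as its phenoxide, hence concentrated base and a long reaction time) and E1cB dehydration gives the conjugated (E)-enone, with MOM and benzyl ethers inert to base.

Step 4
Reactants: 5 (E)-enone
Product: 6 3-[2-(benzyloxy)-6-hydroxy-4-(methoxymethoxy)phenyl]-1-[4-(benzyloxy)phenyl]propan-1-one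
Conditions: H2 (1 atm), Pd/C (10%), Ph2S (cat.), EtOAc, rt
Reagents that add atoms: none
Why: Chemoselective heterogeneous hydrogenation; Pd/C moderated with diphenyl sulfide saturates the enone C=C while aryl benzyl ethers and the aryl ketone are retained.

Step 5
Reactants: 6 saturated ketone
Product: 7 (R)-3-[2-(benzyloxy)-6-hydroxy-4-(methoxymethoxy)phenyl]-1-[4-(benzyloxy)phenyl]propan-1-ol
Conditions: RuCl(p-cymene)[(R,R)-TsDPEN] (2 mol %), HCO2Na, MeOH/H2O, 40 °C
Reagents that add atoms: none
Why: Noyori asymmetric transfer hydrogenation of an aryl alkyl ketone; the (R,R)-ligand delivers hydride to the face that gives the (R)-carbinol (aryl/η6-arene contact in the six-membered transition state), and neutral aqueous formate keeps the p-alkoxybenzylic alcohol away from acid.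

Step 6
Reactants: 7 (R)-carbinol
Product: 8 (S)-5-(benzyloxy)-2-[4-(benzyloxy)phenyl]-7-(methoxymethoxy)chromane
Conditions: PPh3, DIAD, toluene/THF, 0 °C
Reagents that add atoms: none
Why: Intramolecular Mitsunobu etherification (6-exo-tet); the phenol displaces the alkoxyphosphonium group with inversion, so the (R)-carbinol becomes the (S)-configured C2'', and low temperature in a weakly polar medium suppresses ionisation of the p-benzyloxybenzylic centre.

Step 7
Reactants: 8 (S)-flavan
Product: 9 (S)-5-(benzyloxy)-2-[4-(benzyloxy)phenyl]-8-iodo-7-(methoxymethoxy)chromane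
Conditions: NIS (1.05 equiv), DMF, 0 °C, dark
Reagents that add atoms: N-iodosuccinimide, O=C1CCC(=O)N1I
Why: Electrophilic aromatic iodination of the trioxygenated ring D; C8'' (between O1'', tied back in ring E, and the small MOM ether) is less hindered than C6'' (between OMOM and OBn), the preference known from 8-halogenation of per-O-benzylated flavan-3-ols, and no acid is present to cleave the MOM ether.

Step 8
Reactants: 9 8''-iodoflavan; 10 1-(benzyloxy)-4-ethynylbenzene
Product: 11 (S)-5-(benzyloxy)-2-[4-(benzyloxy)phenyl]-8-{[4-(benzyloxy)phenyl]ethynyl}-7-(methoxymethoxy)chromane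
Conditions: PdCl2(PPh3)2 (5 mol %), CuI (10 mol %), Et3N/DMF, 60 °C, degassed
Reagents that add atoms: none
Why: Sonogashira coupling; the MOM ether on O7'' prevents the metal-induced closure to a 2-arylbenzofuran that a free ortho-iodophenol would undergo, heating compensates for the electron-rich di-ortho-oxygenated iodide, and excess 10 allows for oxidative dimerisation.

Step 9
Reactants: 11 alkynyl MOM ether
Product: 12 (S)-5-(benzyloxy)-2-[4-(benzyloxy)phenyl]-8-{[4-(benzyloxy)phenyl]ethynyl}chroman-7-ol
Conditions: HCl (3 M aq, cat.), MeOH/THF, 40 °C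
Reagents that add atoms: none
Why: Acid-catalysed acetal exchange removes the MOM group; benzyl ethers and the flavan are stable, and dilute acid at moderate temperature is not expected to trigger 5-endo hydroalkoxylation of the alkyne.

Step 10
Reactants: 13 3,5-bis(benzyloxy)phenol
Product: 14 1,3-bis(benzyloxy)-5-(methoxymethoxy)benzene
Conditions: MOMCl, i-Pr2NEt, CH2Cl2, 0 °C to rt
Reagents that add atoms: chloromethyl methyl ether (MOMCl), COCCl
Why: O-alkylation of the phenol; the MOM group is both the removable mask of the future O1 and the directing group for step 11.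

Step 11
Reactants: 14 1,3-bis(benzyloxy)-5-(methoxymethoxy)benzene
Product: 16 1,5-bis(benzyloxy)-2-iodo-3-(methoxymethoxy)benzene, via aryllithium 15 (not isolated)
Conditions: n-BuLi (1.1 equiv), THF, 0 °C; then I2, −78 °C to rt
Reagents that add atoms: iodine, II
Why: Directed ortho-metalation; the chelating MOM ether directs n-BuLi to the position it shares with a benzyloxy group (two equivalent sites by symmetry) in preference to the position between the two benzyloxy groups, and the aryllithium is iodinated.

Step 12
Reactants: 12 (S)-8''-alkynylflavan-7''-ol; 16 ring A iodide; 17 carbon monoxide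
Product: 18 3-aroyl-2-arylbenzofuran fused to the (S)-flavan: furan ring F across O7''/C8'' of (S)-5''-benzyloxy-2''-(4-benzyloxyphenyl)chroman, with 4-benzyloxyphenyl (ring B) on C2 and the 2,4-bis(benzyloxy)-6-(methoxymethoxy)benzoyl group (ring A and C4) on C3
Conditions: Pd(PPh3)4 (10 mol %), K2CO3 (3 equiv), CO (1 atm), MeCN/THF, 50 °C; 16 in excess (1.5 equiv)
Reagents that add atoms: none
Why: Zerovalent palladium adds oxidatively to the C–I bond of 16 and CO inserts to give an aroyl complex of divalent palladium (C4–C4a). This electrophilic complex binds the alkyne of the phenoxide of 12, and O7'' attacks the alkyne carbon that carries ring B anti to the metal, forming C2–O7'' and closing ring F in the 5-endo-dig mode, the only closure the ortho relationship allows. Reductive elimination from the resulting (benzofuran-3-yl)(aroyl)palladium forms C3–C4 and returns zerovalent palladium. The closest known reaction type is the palladium-catalysed carbonylative cyclisation of 2-alkynylphenols with aryl iodides to 2-substituted 3-aroylbenzofurans. No stereocentre is formed, and C2'' is remote from every bond made and not epimerisable by carbonate. The step needs chemoselectivity for acyl transfer over direct 3-arylation, proton-terminated cycloisomerisation and O-acylation of the phenoxide. CO insertion into the di-ortho-substituted aryl–palladium bond relieves strain and is driven further by CO pressure, and the weak heterogeneous base keeps the phenoxide concentration low. The two ortho oxygens of 16 slow oxidative addition, hence the raised catalyst loading and temperature.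

Step 13
Reactants: 18 MOM-protected 3-aroylbenzofuran
Product: 19 the same benzofuran with a free ring A phenol (2,4-bis(benzyloxy)-6-hydroxybenzoyl group on C3)
Conditions: HCl (3 M aq), MeOH/THF, 45 °C
Reagents that add atoms: none
Why: Acidic cleavage of the MOM ether, accelerated by the ortho carbonyl group to which the freed phenol becomes hydrogen-bonded; benzyl ethers, the benzofuran and the flavan are unaffected.

Step 14
Reactants: 19 3-(2-hydroxyaroyl)-2-arylbenzofuran
Product: 21 pentabenzyl ether of the target (2R,3R,2''S), via benzofuran 2,3-epoxide 20 (not isolated)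
Conditions: [N,N'-bis(3,5-di-tert-butylsalicylidene)-trans-cyclohexane-1,2-diaminato]MnCl (10 mol %, catalyst enantiomer chosen for the (2R,3R)-ketal), NMO (5 equiv), mCPBA (2 equiv), CH2Cl2, −78 to −30 °C
Reagents that add atoms: meta-chloroperoxybenzoic acid (mCPBA), O=C(OO)c1cccc(Cl)c1
Why: Proposed new method: the pentavalent manganese-oxo species generated from the trivalent manganese salen chloride and mCPBA/NMO should transfer oxygen to the nucleophilic C3 terminus of the enol-ether-like C2=C3 bond (the developing radical or cation at C2 is stabilised by O7'' and ring B), and epoxide 20 is then opened at C2 by the hydrogen-bonded ring A phenol in a 6-exo closure of ring C anti to the new C3–O bond, which the six/five fusion allows only as the cis ketal; C3 is therefore set by catalyst-controlled delivery to the Si face of C3 (the complex is selected for this face, its two antipodes being equally available) and C2 follows from the ring fusion; the closest known reaction types are the Jacobsen–Katsuki epoxidation of indene, chromenes and isoflavones and the dimethyldioxirane epoxidation of 2,3-disubstituted benzofurans with nucleophilic opening at C2.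

Step 15
Reactants: 21 pentabenzyl ether
Product: 22 target CNP0208300.2
Conditions: H2 (1 atm), Pd/C (10%), EtOAc/MeOH, rt
Reagents that add atoms: none
Why: Hydrogenolysis of five aryl benzyl ethers under neutral conditions; these primary benzylic C–O bonds should react much faster than the tertiary ketal C2–O bonds, the tertiary C3 carbinol and the secondary C2''–O1'' bond of the flavan, so the three stereocentres should remain untouched if the reaction is stopped at completion.

## Compound list

1 | 2,4,6-trihydroxybenzaldehyde | O=Cc1c(O)cc(O)cc1O | starting material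
2 | 2,6-dihydroxy-4-(methoxymethoxy)benzaldehyde | O=Cc1c(O)cc(OCOC)cc1O | intermediate
3 | 2-(benzyloxy)-6-hydroxy-4-(methoxymethoxy)benzaldehyde | O=Cc1c(O)cc(OCOC)cc1OCc1ccccc1 | intermediate
4 | 4'-benzyloxyacetophenone | CC(=O)c1ccc(OCc2ccccc2)cc1 | starting material
5 | (E)-3-[2-(benzyloxy)-6-hydroxy-4-(methoxymethoxy)phenyl]-1-[4-(benzyloxy)phenyl]prop-2-en-1-one | O=C(/C=C/c1c(O)cc(OCOC)cc1OCc1ccccc1)c1ccc(OCc2ccccc2)cc1 | intermediate
6 | 3-[2-(benzyloxy)-6-hydroxy-4-(methoxymethoxy)phenyl]-1-[4-(benzyloxy)phenyl]propan-1-one | O=C(CCc1c(O)cc(OCOC)cc1OCc1ccccc1)c1ccc(OCc2ccccc2)cc1 | intermediate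
7 | (R)-3-[2-(benzyloxy)-6-hydroxy-4-(methoxymethoxy)phenyl]-1-[4-(benzyloxy)phenyl]propan-1-ol | O[C@@H](c1ccc(OCc2ccccc2)cc1)CCc1c(O)cc(OCOC)cc1OCc1ccccc1 | intermediate
8 | (S)-5-(benzyloxy)-2-[4-(benzyloxy)phenyl]-7-(methoxymethoxy)chromane | COCOc1cc(OCc2ccccc2)c2c(c1)O[C@H](c1ccc(OCc3ccccc3)cc1)CC2 | intermediate
9 | (S)-5-(benzyloxy)-2-[4-(benzyloxy)phenyl]-8-iodo-7-(methoxymethoxy)chromane | COCOc1cc(OCc2ccccc2)c2c(c1I)O[C@H](c1ccc(OCc3ccccc3)cc1)CC2 | intermediate
10 | 1-(benzyloxy)-4-ethynylbenzene | C#Cc1ccc(OCc2ccccc2)cc1 | starting material
11 | (S)-5-(benzyloxy)-2-[4-(benzyloxy)phenyl]-8-{[4-(benzyloxy)phenyl]ethynyl}-7-(methoxymethoxy)chromane | COCOc1cc(OCc2ccccc2)c2c(c1C#Cc1ccc(OCc3ccccc3)cc1)O[C@H](c1ccc(OCc3ccccc3)cc1)CC2 | intermediate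
12 | (S)-5-(benzyloxy)-2-[4-(benzyloxy)phenyl]-8-{[4-(benzyloxy)phenyl]ethynyl}chroman-7-ol | Oc1cc(OCc2ccccc2)c2c(c1C#Cc1ccc(OCc3ccccc3)cc1)O[C@H](c1ccc(OCc3ccccc3)cc1)CC2 | intermediate
13 | 3,5-bis(benzyloxy)phenol | Oc1cc(OCc2ccccc2)cc(OCc2ccccc2)c1 | starting material
14 | 1,3-bis(benzyloxy)-5-(methoxymethoxy)benzene | COCOc1cc(OCc2ccccc2)cc(OCc2ccccc2)c1 | intermediate
15 | [2,4-bis(benzyloxy)-6-(methoxymethoxy)phenyl]lithium | [Li]c1c(OCOC)cc(OCc2ccccc2)cc1OCc1ccccc1 | intermediate (not isolated)
16 | 1,5-bis(benzyloxy)-2-iodo-3-(methoxymethoxy)benzene | Ic1c(OCOC)cc(OCc2ccccc2)cc1OCc1ccccc1 | intermediate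
17 | carbon monoxide | [C-]#[O+] | starting material
18 | 3-aroyl-2-arylbenzofuran on the (S)-flavan: ring F across O7''/C8'' of (S)-5''-benzyloxy-2''-(4-benzyloxyphenyl)chroman; C2 bears 4-benzyloxyphenyl; C3 bears 2,4-bis(benzyloxy)-6-(methoxymethoxy)benzoyl | O=C(c1c(OCOC)cc(OCc2ccccc2)cc1OCc1ccccc1)c1c(-c2ccc(OCc3ccccc3)cc2)oc2cc(OCc3ccccc3)c3c(c12)O[C@H](c1ccc(OCc2ccccc2)cc1)CC3 | intermediate
19 | as 18, with a 2,4-bis(benzyloxy)-6-hydroxybenzoyl group on C3 (free ring A phenol) | O=C(c1c(O)cc(OCc2ccccc2)cc1OCc1ccccc1)c1c(-c2ccc(OCc3ccccc3)cc2)oc2cc(OCc3ccccc3)c3c(c12)O[C@H](c1ccc(OCc2ccccc2)cc1)CC3 | intermediate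
20 | (2S,3R)-2,3-epoxide of 19 (epoxide oxygen on the Si face of C3; 2''S) | O=C(c1c(O)cc(OCc2ccccc2)cc1OCc1ccccc1)[C@@]12O[C@]1(c1ccc(OCc3ccccc3)cc1)Oc1cc(OCc3ccccc3)c3c(c12)O[C@H](c1ccc(OCc2ccccc2)cc1)CC3 | intermediate (not isolated)
21 | pentabenzyl ether of the target: (2R,3R,2''S), cis-fused rings C/F, 3-OH free, benzyl on O5, O7, O4' (ring B), O5'' and the ring G oxygen | O=C1c2c(OCc3ccccc3)cc(OCc3ccccc3)cc2O[C@@]2(c3ccc(OCc4ccccc4)cc3)Oc3cc(OCc4ccccc4)c4c(c3[C@@]12O)O[C@H](c1ccc(OCc3ccccc3)cc1)CC4 | intermediate
22 | CNP0208300.2: (2R,3R)-3,5,7-trihydroxy-2-(4-hydroxyphenyl)chroman-4-one with C2 bonded to O7'' and C3 bonded to C8'' of (2''S)-5''-hydroxy-2''-(4-hydroxyphenyl)chroman (cis-fused furan ring F) | O=C1c2c(O)cc(O)cc2O[C@@]2(c3ccc(O)cc3)Oc3cc(O)c4c(c3[C@@]12O)O[C@H](c1ccc(O)cc1)CC4 | target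

## Step count and least certain steps

Total: 15 steps. Longest linear sequence: 13 steps (steps 1–9 and 12–15 from 1); the ring A branch is 2 steps (10, 11).

**Step 14 (proposed new method).** The hindered, tetrasubstituted, acyl-bearing C2=C3 bond may react too slowly with the bulky manganese-oxo species, or facial selectivity may be poor. The free phenol or ring D may be over-oxidised, or the opened epoxide may suffer a 1,2-aroyl shift before the phenol closes ring C. Fallback without catalyst control, using known chemistry: starting from 19, epoxidation with dimethyldioxirane in acetone/CH2Cl2 at −20 °C (the established oxidant for 2,3-disubstituted benzofurans and flavones), followed by the same spontaneous phenol capture, should give 21 together with the (2S,3S,2''S)-diastereomer of 21, F1. Because C2'' is fixed, the two are diastereomers and are separated by chromatography; the route is rejoined at 21.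

**Step 12 (key step).** Oxidative addition to the di-ortho-oxygenated iodide may be slow enough for base- or palladium-induced cycloisomerisation of 12 to the 3-unsubstituted benzofuran to take over. Acyl transfer may also lose to O-acylation of the phenoxide or to direct arylation. Fallback that assembles the same ketone stepwise: starting from 12 and 14, iodocyclisation of 12 (I2, NaHCO3, MeCN, rt) gives the 3-iodo-2-arylbenzofuran fused to the flavan, F2. Lithiation of 14 as in step 11 with a DMF quench gives 2,4-bis(benzyloxy)-6-(methoxymethoxy)benzaldehyde, F3. Iodine–magnesium exchange on F2 (i-PrMgCl·LiCl, THF, −30 °C; the magnesium species does not fragment to the alkynylphenoxide as the lithium one would) and addition to F3 give the diaryl carbinol F4 as a mixture of epimers. Dess–Martin periodinane oxidises it to 18, where the route resumes.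

**Step 6.** The activated p-benzyloxybenzylic alkoxyphosphonium ion may ionise, eroding the enantiomeric purity of C2'' or eliminating to a styrene. Fallback that avoids substitution at the benzylic carbon: starting from 6, cyclodehydration (PPTS, toluene, 4 Å sieves, 80 °C) gives 5-(benzyloxy)-2-[4-(benzyloxy)phenyl]-7-(methoxymethoxy)-4H-chromene, F5. Iridium-catalysed asymmetric hydrogenation of its enol-ether double bond ([Ir(cod)(PHOX)]BArF-type catalyst with the ligand antipode that gives the S product, H2 50 bar, CH2Cl2) leads to 8; benzyl ethers are not cleaved by the homogeneous catalyst.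

**Step 11.** Metalation may occur partly between the two benzyloxy groups or at a benzylic CH2 (followed by Wittig rearrangement), giving the wrong iodide. Fallback by electrophilic substitution: starting from 13, iodination ortho to the free hydroxyl (NIS, CH2Cl2, −40 °C; the para position is flanked by two benzyloxy groups) gives 3,5-bis(benzyloxy)-2-iodophenol, F6, which is converted to 16 with MOMCl and i-Pr2NEt.

**Step 15.** Reductive cleavage may extend to the benzylic C–O bonds of the ketal or of the flavan, or debenzylation may stall part-way. Fallback without a reductant: starting from 21, BCl3 with pentamethylbenzene as cation scavenger in CH2Cl2 at −78 °C removes the aryl benzyl ethers by Lewis-acid-assisted ionisation and gives 22 directly.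

## Further compounds

F1 | step 14 | (2S,3S,2''S)-diastereomer of 21 | O=C1c2c(OCc3ccccc3)cc(OCc3ccccc3)cc2O[C@]2(c3ccc(OCc4ccccc4)cc3)Oc3cc(OCc4ccccc4)c4c(c3[C@]12O)O[C@H](c1ccc(OCc3ccccc3)cc1)CC4
F2 | step 12 | 3-iodo-2-(4-benzyloxyphenyl)benzofuran fused across O7''/C8'' of (S)-5''-benzyloxy-2''-(4-benzyloxyphenyl)chroman | Ic1c(-c2ccc(OCc3ccccc3)cc2)oc2cc(OCc3ccccc3)c3c(c12)O[C@H](c1ccc(OCc2ccccc2)cc1)CC3
F3 | step 12 | 2,4-bis(benzyloxy)-6-(methoxymethoxy)benzaldehyde | O=Cc1c(OCOC)cc(OCc2ccccc2)cc1OCc1ccccc1
F4 | step 12 | carbinol corresponding to 18 (C4–OH, mixture of epimers at C4, 2''S) | OC(c1c(OCOC)cc(OCc2ccccc2)cc1OCc1ccccc1)c1c(-c2ccc(OCc3ccccc3)cc2)oc2cc(OCc3ccccc3)c3c(c12)O[C@H](c1ccc(OCc2ccccc2)cc1)CC3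
F5 | step 6 | 5-(benzyloxy)-2-[4-(benzyloxy)phenyl]-7-(methoxymethoxy)-4H-chromene | COCOc1cc(OCc2ccccc2)c2c(c1)OC(c1ccc(OCc3ccccc3)cc1)=CC2
F6 | step 11 | 3,5-bis(benzyloxy)-2-iodophenol | Oc1cc(OCc2ccccc2)cc(OCc2ccccc2)c1I
F0 | step 15 | none | none
A1 | alternative 1 | (E)-α-(flavan-8''-yl)-2'-hydroxychalcone: 1-[2,4-bis(benzyloxy)-6-hydroxyphenyl]-3-[4-(benzyloxy)phenyl]-2-[(S)-5''-benzyloxy-2''-(4-benzyloxyphenyl)-7''-(methoxymethoxy)chroman-8''-yl]prop-2-en-1-one | O=C(c1c(O)cc(OCc2ccccc2)cc1OCc1ccccc1)/C(=C/c1ccc(OCc2ccccc2)cc1)c1c(OCOC)cc(OCc2ccccc2)c2c1O[C@H](c1ccc(OCc3ccccc3)cc1)CC2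
A2 | alternative 1 | 5,7-bis(benzyloxy)-2-(4-benzyloxyphenyl)-3-hydroxy-3-[(S)-flavan-8''-yl]chroman-4-one with C2–H (ring B trans to 3-OH) | O=C1c2c(OCc3ccccc3)cc(OCc3ccccc3)cc2O[C@@H](c2ccc(OCc3ccccc3)cc2)[C@@]1(O)c1c(OCOC)cc(OCc2ccccc2)c2c1O[C@H](c1ccc(OCc3ccccc3)cc1)CC2
A3 | alternative 2 | 5,7-bis(benzyloxy)-2-(4-benzyloxyphenyl)-3-[(S)-5''-benzyloxy-2''-(4-benzyloxyphenyl)-7''-hydroxychroman-8''-yl]chromen-4-one | O=c1c(-c2c(O)cc(OCc3ccccc3)c3c2O[C@H](c2ccc(OCc4ccccc4)cc2)CC3)c(-c2ccc(OCc3ccccc3)cc2)oc2cc(OCc3ccccc3)cc(OCc3ccccc3)c12
A4 | alternative 2 | pentabenzyl ether of the target (identical with 21) | O=C1c2c(OCc3ccccc3)cc(OCc3ccccc3)cc2O[C@@]2(c3ccc(OCc4ccccc4)cc3)Oc3cc(OCc4ccccc4)c4c(c3[C@@]12O)O[C@H](c1ccc(OCc3ccccc3)cc1)CC4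
A5 | alternative 3 | (E)-1-[2,4-bis(benzyloxy)-6-hydroxyphenyl]-3-[(S)-5''-benzyloxy-2''-(4-benzyloxyphenyl)-7''-(methoxymethoxy)chroman-8''-yl]prop-2-en-1-one | O=C(/C=C/c1c(OCOC)cc(OCc2ccccc2)c2c1O[C@H](c1ccc(OCc3ccccc3)cc1)CC2)c1c(O)cc(OCc2ccccc2)cc1OCc1ccccc1
A6 | alternative 3 | 5,7-bis(benzyloxy)-3-[(S)-5''-benzyloxy-2''-(4-benzyloxyphenyl)-7''-(methoxymethoxy)chroman-8''-yl]chromen-4-one (isoflavone, C2–H) | O=c1c(-c2c(OCOC)cc(OCc3ccccc3)c3c2O[C@H](c2ccc(OCc4ccccc4)cc2)CC3)coc2cc(OCc3ccccc3)cc(OCc3ccccc3)c12
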